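**Retrosynthetic overview**
1. Target 21 ⇐ chloride opening (at CH2) of the (2S)-2-methylglycidate ester of macrocycle 20.
2. 20 ⇐ closure of the ten-membered carbocycle at C5–C6: intramolecular nitroaldol of a C5 nitronate onto the C6 aldehyde of a hydroxybutenolide, relactonisation, loss of HNO2 (gives the 5E enol-lactone alkene).
3. Nitro hemiketal 16 ⇐ catalytic asymmetric addition of nitromethane to the methyl ketone of 1,4-diketone 14 with hemiketal trapping (oxolane ring, C4, C1); 14 ⇐ oxidative unmasking of a 2-methylfuran.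
4. Ester 12 ⇐ esterification (C8–O), hydroxymethyl Stille coupling (C13) and Ni/Cr coupling (C7–C8) of aldehyde 3 with dibromobutenolide 5 (from mucobromic acid).
5. Aldehyde 3 ⇐ organocatalytic Friedel–Crafts alkylation of 2-methylfuran with crotonaldehyde (C10). Ring order: butenolide (bought in) → oxolane hemiketal → ten-membered carbocycle.

**Assumptions and conventions.** Germacrane numbering is used for atom labels (C1 hemiketal carbon, C4 methyl-bearing ether carbon, C5=C6 enol-lactone alkene, C7=C11 butenolide alkene, C8 acyloxy carbon, C10 methyl-bearing CH, C13 CH2OAc). The target read from the SMILES is 1S,4R,5E,8R,10R with a (2R) side chain. Mucobromic acid is counted as achiral, since its lactol carbon is racemic and freely epimerising through the open (Z)-formyl acid. "BL" stands for the (2RS)-4-(acetoxymethyl)-2-[(tert-butyldimethylsilyl)oxy]-5-oxo-2,5-dihydrofuran-3-yl group.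

**Step 1**
Reactants: 1 2-methylfuran; 2 (E)-but-2-enal
Product: 3 (3R)-3-(5-methylfuran-2-yl)butanal
Conditions: (2S,5S)-5-benzyl-2-tert-butyl-3-methylimidazolidin-4-one·TFA (20 mol %), CH2Cl2/i-PrOH 85:15, −60 °C
Reagents that add atoms: none
Why: Iminium-ion organocatalytic Friedel–Crafts alkylation with the second-generation MacMillan imidazolidinone; the free furan α-carbon adds to the unshielded face of the E-iminium ion and sets C10 as R, the first stereocentre.

**Step 2**
Reactants: 4 mucobromic acid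
Product: 5 3,4-dibromo-5-[(tert-butyldimethylsilyl)oxy]furan-2(5H)-one
Conditions: TBSOTf, 2,6-lutidine, CH2Cl2, −78 → 0 °C
Reagents that add atoms: tert-butyldimethylsilyl triflate (CC(C)(C)[Si](C)(C)OS(=O)(=O)C(F)(F)F)
Why: O-silylation of the lactol with a non-nucleophilic base masks the latent C6 aldehyde as a fluoride-labile silyl acylal.

**Step 3**
Reactants: 3 (3R)-3-(5-methylfuran-2-yl)butanal; 5 3,4-dibromo-5-[(tert-butyldimethylsilyl)oxy]furan-2(5H)-one
Product: 6 (5RS)-3-bromo-5-[(tert-butyldimethylsilyl)oxy]-4-[(1R,3R)-1-hydroxy-3-(5-methylfuran-2-yl)butyl]furan-2(5H)-one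
Conditions: CrCl2 (3 equiv), Kishi-type valinol-derived oxazoline–N-aryl methanesulfonamide ligand (3.3 equiv, enantiomer that delivers the 1R carbinol), Et3N (3.3 equiv), THF, rt, 1 h; then NiCl2 (0.1 equiv), 5, 3, rt
Reagents that add atoms: none
Why: Asymmetric Nozaki–Hiyama–Kishi coupling; nickel inserts into the more electrophilic β C–Br bond, the alkenylchromium adds to the aldehyde under ligand control to set C8 as R, and the α C–Br bond is kept for step 4.

**Step 4**
Reactants: 6 (5RS)-3-bromo-5-[(tert-butyldimethylsilyl)oxy]-4-[(1R,3R)-1-hydroxy-3-(5-methylfuran-2-yl)butyl]furan-2(5H)-one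
Product: 8 [(5RS)-5-[(tert-butyldimethylsilyl)oxy]-4-[(1R,3R)-1-hydroxy-3-(5-methylfuran-2-yl)butyl]-2-oxo-2,5-dihydrofuran-3-yl]methyl acetate, via diol 7 (not isolated)
Conditions: Bu3SnCH2OH (1.5 equiv), Pd(PPh3)4 (5 mol %), CuI (10 mol %), DMF, 60 °C; then pyridine, Ac2O (1.1 equiv), −20 °C
Reagents that add atoms: (tributylstannyl)methanol (CCCC[Sn](CCCC)(CCCC)CO); acetic anhydride (CC(=O)OC(C)=O)
Why: Stille coupling of the α-bromobutenolide with the oxygen-activated hydroxymethyl stannane installs C13, then chemoselective acetylation of the primary allylic alcohol over the hindered secondary one; no stereocentre is touched.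

**Step 5**
Reactants: 9 2-methylprop-2-en-1-ol
Product: 10 [(2R)-2-methyloxiran-2-yl]methanol
Conditions: Ti(OiPr)4 (5 mol %), D-(−)-diisopropyl tartrate (6 mol %), t-BuOOH, 4 Å MS, CH2Cl2, −20 °C
Reagents that add atoms: tert-butyl hydroperoxide (CC(C)(C)OO)
Why: Sharpless–Katsuki asymmetric epoxidation; the D-tartrate catalyst delivers oxygen to the alkene face that gives the R epoxide.

**Step 6**
Reactants: 10 [(2R)-2-methyloxiran-2-yl]methanol
Product: 11 (2S)-2-methyloxirane-2-carboxylic acid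
Conditions: TEMPO (20 mol %), PhI(OAc)2 (2.2 equiv), MeCN/H2O 1:1, rt
Reagents that add atoms: water (O)
Why: Oxoammonium (TEMPO) oxidation of the primary alcohol through the aldehyde hydrate; the quaternary centre is untouched and its descriptor changes only by the priority rules.

**Step 7**
Reactants: 8 [(5RS)-5-[(tert-butyldimethylsilyl)oxy]-4-[(1R,3R)-1-hydroxy-3-(5-methylfuran-2-yl)butyl]-2-oxo-2,5-dihydrofuran-3-yl]methyl acetate; 11 (2S)-2-methyloxirane-2-carboxylic acid
Product: 12 (1R,3R)-1-(BL)-3-(5-methylfuran-2-yl)butyl (2S)-2-methyloxirane-2-carboxylate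
Conditions: 2,4,6-trichlorobenzoyl chloride, Et3N, toluene, rt; then 8, DMAP, rt
Reagents that add atoms: none
Why: Yamaguchi esterification through the mixed anhydride; acylation at oxygen keeps the C8 configuration.

**Step 8**
Reactants: 12 (1R,3R)-1-(BL)-3-(5-methylfuran-2-yl)butyl (2S)-2-methyloxirane-2-carboxylate
Product: 14 (1R,3R)-1-(BL)-3-methyl-4,7-dioxooctyl (2S)-2-methyloxirane-2-carboxylate, via cis-enedione 13 (not isolated)
Conditions: O2, hν (green LEDs), rose bengal (1 mol %), CH2Cl2/MeOH 4:1, −78 °C; Me2S; then Zn, AcOH, 0 °C, 15 min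
Reagents that add atoms: dioxygen (O=O)
Why: [4+2] cycloaddition of singlet oxygen to the electron-rich 2,5-dialkylfuran (the electron-poor butenolide is inert), reductive opening to the cis-enedione, and Zn/AcOH conjugate reduction to the 1,4-diketone; C10 is not involved.

**Step 9**
Reactants: 14 (1R,3R)-1-(BL)-3-methyl-4,7-dioxooctyl (2S)-2-methyloxirane-2-carboxylate; 15 nitromethane
Product: 16 (1R,3R)-1-(BL)-3-[(2RS,5R)-2-hydroxy-5-methyl-5-(nitromethyl)oxolan-2-yl]butyl (2S)-2-methyloxirane-2-carboxylate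
Conditions: MeNO2 (neat, 30 equiv), chiral bifunctional iminophosphorane–thiourea organocatalyst (10 mol %, enantiomer that gives the 5R oxolane), −20 °C, 48 h; AcOH quench
Reagents that add atoms: none
Why: Proposed new method: the chiral bifunctional Brønsted base deprotonates nitromethane and holds the nitronate on its thiourea, while the iminophosphonium N–H activates the less hindered methyl ketone (C4) and uses the γ-keto group (C1) as a second hydrogen-bond anchor to tell the two ketone faces apart; the tertiary alkoxide is captured at once by C1=O as a five-membered hemiketal, which takes it out of the retro-nitroaldol equilibrium so that C4–C5 bond formation is kinetically controlled and sets C4 as R; the closest known reaction types are organocatalytic Henry (nitroaldol) reactions of activated ketones such as α-keto esters and base-mediated racemic nitroaldol additions to simple ketones.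

**Step 10**
Reactants: 16 (1R,3R)-1-(BL)-3-[(2RS,5R)-2-hydroxy-5-methyl-5-(nitromethyl)oxolan-2-yl]butyl (2S)-2-methyloxirane-2-carboxylate
Product: 20 (1S,4R,5E,8R,10R)-13-acetoxy-1-hydroxy-8-[(2S)-2-methyloxirane-2-carbonyloxy]-1,4-epoxygermacra-5,7(11)-dien-12,6-olide, via lactol 17 (not isolated), via nitroaldol acid 18 (not isolated), via nitrolactone 19 (not isolated)
Conditions: TBAF (2.0 equiv), THF (0.002 M), −20 → 0 °C; AcOH (2.0 equiv), rt, 2 h; DBU (2.0 equiv), 0 °C → rt
Reagents that add atoms: none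
Why: Fluoride unmasks the hydroxybutenolide, whose open (Z)-formyl acrylate form undergoes an intramolecular Henry reaction with the C5 nitronate (ring closure templated by the cis-2,5-disubstituted oxolane); acid relactonises, and DBU-induced E1cB loss of nitrite from the γ-deprotonated butenolide gives the enol-lactone alkene, whose 5E geometry and the 1S hemiketal configuration are enforced by the bridged ring.

**Step 11**
Reactants: 20 (1S,4R,5E,8R,10R)-13-acetoxy-1-hydroxy-8-[(2S)-2-methyloxirane-2-carbonyloxy]-1,4-epoxygermacra-5,7(11)-dien-12,6-olide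
Product: 21 (1S,4R,5E,8R,10R)-13-acetoxy-8-[(2R)-3-chloro-2-hydroxy-2-methylpropanoyloxy]-1-hydroxy-1,4-epoxygermacra-5,7(11)-dien-12,6-olide
Conditions: HCl (1 M in Et2O, 2 equiv), CH2Cl2, −20 → 0 °C
Reagents that add atoms: hydrogen chloride (Cl)
Why: Acid-promoted SN2 opening of the glycidic ester by chloride at the unsubstituted CH2; the tertiary carbon is not touched, so the side-chain centre is retained and becomes 2R by the priority rules.

**Compound list**
1 | 2-methylfuran | Cc1ccco1 | starting material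
2 | (E)-but-2-enal (crotonaldehyde) | C/C=C/C=O | starting material
3 | (3R)-3-(5-methylfuran-2-yl)butanal | Cc1ccc(o1)[C@H](C)CC=O | intermediate
4 | mucobromic acid, 3,4-dibromo-5-hydroxyfuran-2(5H)-one (labile racemic lactol) | OC1OC(=O)C(Br)=C1Br | starting material
5 | 3,4-dibromo-5-[(tert-butyldimethylsilyl)oxy]furan-2(5H)-one (racemic) | CC(C)(C)[Si](C)(C)OC1OC(=O)C(Br)=C1Br | intermediate
6 | (5RS)-3-bromo-5-[(tert-butyldimethylsilyl)oxy]-4-[(1R,3R)-1-hydroxy-3-(5-methylfuran-2-yl)butyl]furan-2(5H)-one | Cc1ccc(o1)[C@H](C)C[C@@H](O)C2=C(Br)C(=O)OC2O[Si](C)(C)C(C)(C)C | intermediate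
7 | (5RS)-5-[(tert-butyldimethylsilyl)oxy]-3-(hydroxymethyl)-4-[(1R,3R)-1-hydroxy-3-(5-methylfuran-2-yl)butyl]furan-2(5H)-one | Cc1ccc(o1)[C@H](C)C[C@@H](O)C2=C(CO)C(=O)OC2O[Si](C)(C)C(C)(C)C | intermediate
8 | [(5RS)-5-[(tert-butyldimethylsilyl)oxy]-4-[(1R,3R)-1-hydroxy-3-(5-methylfuran-2-yl)butyl]-2-oxo-2,5-dihydrofuran-3-yl]methyl acetate | Cc1ccc(o1)[C@H](C)C[C@@H](O)C2=C(COC(C)=O)C(=O)OC2O[Si](C)(C)C(C)(C)C | intermediate
9 | 2-methylprop-2-en-1-ol | CC(=C)CO | starting material
10 | [(2R)-2-methyloxiran-2-yl]methanol | OC[C@@]1(C)OC1 | intermediate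
11 | (2S)-2-methyloxirane-2-carboxylic acid | OC(=O)[C@@]1(C)OC1 | intermediate
12 | (1R,3R)-1-(BL)-3-(5-methylfuran-2-yl)butyl (2S)-2-methyloxirane-2-carboxylate | Cc1ccc(o1)[C@H](C)C[C@@H](OC(=O)[C@@]3(C)OC3)C2=C(COC(C)=O)C(=O)OC2O[Si](C)(C)C(C)(C)C | intermediate
13 | (1R,3R,5Z)-1-(BL)-3-methyl-4,7-dioxooct-5-en-1-yl (2S)-2-methyloxirane-2-carboxylate | CC(=O)/C=C\C(=O)[C@H](C)C[C@@H](OC(=O)[C@@]3(C)OC3)C2=C(COC(C)=O)C(=O)OC2O[Si](C)(C)C(C)(C)C | intermediate
14 | (1R,3R)-1-(BL)-3-methyl-4,7-dioxooctyl (2S)-2-methyloxirane-2-carboxylate | CC(=O)CCC(=O)[C@H](C)C[C@@H](OC(=O)[C@@]3(C)OC3)C2=C(COC(C)=O)C(=O)OC2O[Si](C)(C)C(C)(C)C | intermediate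
15 | nitromethane | C[N+](=O)[O-] | starting material
16 | (1R,3R)-1-(BL)-3-[(2RS,5R)-2-hydroxy-5-methyl-5-(nitromethyl)oxolan-2-yl]butyl (2S)-2-methyloxirane-2-carboxylate | [O-][N+](=O)C[C@@]3(C)CCC(O)(O3)[C@H](C)C[C@@H](OC(=O)[C@@]4(C)OC4)C2=C(COC(C)=O)C(=O)OC2O[Si](C)(C)C(C)(C)C | intermediate
17 | compound 16 with the silyl acylal cleaved to the free 5-hydroxybutenolide (lactol) | [O-][N+](=O)C[C@@]3(C)CCC(O)(O3)[C@H](C)C[C@@H](OC(=O)[C@@]4(C)OC4)C2=C(COC(C)=O)C(=O)OC2O | intermediate
18 | (1S,4R,8R,10R)-13-acetoxy-1,6-dihydroxy-8-[(2S)-2-methyloxirane-2-carbonyloxy]-5-nitro-1,4-epoxygermacr-7(11)-en-12-oic acid (CO2H cis to C6; C5/C6 epimers) | CC(=O)OC/C(C(O)=O)=C2/C(O)C([N+](=O)[O-])[C@@]3(C)CC[C@](O)(O3)[C@H](C)C[C@H]2OC(=O)[C@@]4(C)OC4 | intermediate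
19 | (1S,4R,8R,10R)-13-acetoxy-1-hydroxy-8-[(2S)-2-methyloxirane-2-carbonyloxy]-5-nitro-1,4-epoxygermacr-7(11)-en-12,6-olide (C5/C6 epimers) | CC(=O)OCC1=C2C(C([N+](=O)[O-])[C@@]3(C)CC[C@](O)(O3)[C@H](C)C[C@H]2OC(=O)[C@@]4(C)OC4)OC1=O | intermediate
20 | (1S,4R,5E,8R,10R)-13-acetoxy-1-hydroxy-8-[(2S)-2-methyloxirane-2-carbonyloxy]-1,4-epoxygermacra-5,7(11)-dien-12,6-olide | CC(=O)OCC1=C2/C(=C\[C@@]3(C)CC[C@](O)(O3)[C@H](C)C[C@H]2OC(=O)[C@@]4(C)OC4)OC1=O | intermediate
21 | (1S,4R,5E,8R,10R)-13-acetoxy-8-[(2R)-3-chloro-2-hydroxy-2-methylpropanoyloxy]-1-hydroxy-1,4-epoxygermacra-5,7(11)-dien-12,6-olide (CNP0414417.2) | CC(=O)OCC1=C2/C(=C\[C@@]3(C)CC[C@](O)(O3)[C@H](C)C[C@H]2OC(=O)[C@@](C)(O)CCl)OC1=O | target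

**Step count and risks**
Total steps: 11. Longest linear sequence: 8 (steps 1, 3, 4, 7, 8, 9, 10, 11).

Three steps most likely to fail:

1. Step 9 (the proposed new asymmetric ketone nitroaldol). Risks are low conversion, poor face selectivity at C4, erosion by retro-nitroaldol, or competing addition at C1. The fallback uses known chemistry, sets out from 14 and returns at 16. Tetramethylguanidine-catalysed nitroaldol addition in neat nitromethane (known for simple ketones) gives 16 together with its oxolane C5 epimer F3. A kinetic resolution by retro-nitroaldol with the heterobimetallic base LaLi3(binaphthoxide)3 then degrades the epimer F3 back to 14 and nitromethane (both recycled) and leaves 16.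

2. Step 10 (desilylation, macrocyclising Henry reaction, relactonisation, loss of HNO2). Risks are oligomerisation, retro-nitroaldol at C4, and loss of the C13 acetate from the butenolide dienolate. The fallback sets out from 16 and returns at 20 by forming the same alkene through a Wittig reaction. A Nef reaction (aqueous TiCl3 buffered with NH4OAc, THF) converts the primary nitro group into the oxolane aldehyde F4. Ph3P·HBF4 in MeCN exchanges the silyloxy acylal for a phosphonium group to give the butenolide phosphonium salt F5. Et3N in CH2Cl2 at high dilution then triggers the intramolecular Wittig olefination, known for 5-phosphonio-butenolides with aldehydes, to close the ring as 20.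

3. Step 3 (ligand-controlled Ni/Cr coupling). Risks are insufficient facial control at C8 and competing insertion at the α C–Br bond. The fallback sets out from 3 and 5 and returns at 6, moving stereocontrol from the C–C bond formation to a ketone reduction. Ligand-free coupling (CrCl2, catalytic NiCl2, DMF) gives 6 mixed with its carbinol epimer F1. Dess–Martin periodinane oxidises the mixture to the acylbutenolide ketone F2, and (S)-2-methyl-CBS-oxazaborolidine with catecholborane at −78 °C reduces it to 6 alone.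

**Further compounds**
F1 | step 3 | (5RS)-3-bromo-5-[(tert-butyldimethylsilyl)oxy]-4-[(1S,3R)-1-hydroxy-3-(5-methylfuran-2-yl)butyl]furan-2(5H)-one | Cc1ccc(o1)[C@H](C)C[C@H](O)C2=C(Br)C(=O)OC2O[Si](C)(C)C(C)(C)C
F2 | step 3 | (5RS)-3-bromo-5-[(tert-butyldimethylsilyl)oxy]-4-[(3R)-3-(5-methylfuran-2-yl)butanoyl]furan-2(5H)-one | Cc1ccc(o1)[C@H](C)CC(=O)C2=C(Br)C(=O)OC2O[Si](C)(C)C(C)(C)C
F3 | step 9 | (1R,3R)-1-(BL)-3-[(2RS,5S)-2-hydroxy-5-methyl-5-(nitromethyl)oxolan-2-yl]butyl (2S)-2-methyloxirane-2-carboxylate | [O-][N+](=O)C[C@]3(C)CCC(O)(O3)[C@H](C)C[C@@H](OC(=O)[C@@]4(C)OC4)C2=C(COC(C)=O)C(=O)OC2O[Si](C)(C)C(C)(C)C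
F4 | step 10 | (1R,3R)-1-(BL)-3-[(2RS,5R)-5-formyl-2-hydroxy-5-methyloxolan-2-yl]butyl (2S)-2-methyloxirane-2-carboxylate | O=C[C@@]3(C)CCC(O)(O3)[C@H](C)C[C@@H](OC(=O)[C@@]4(C)OC4)C2=C(COC(C)=O)C(=O)OC2O[Si](C)(C)C(C)(C)C
F5 | step 10 | [(2RS)-4-(acetoxymethyl)-3-[(1R,3R)-3-[(2RS,5R)-5-formyl-2-hydroxy-5-methyloxolan-2-yl]-1-[(2S)-2-methyloxirane-2-carbonyloxy]butyl]-5-oxo-2,5-dihydrofuran-2-yl]triphenylphosphonium tetrafluoroborate | O=C[C@@]3(C)CCC(O)(O3)[C@H](C)C[C@@H](OC(=O)[C@@]4(C)OC4)C2=C(COC(C)=O)C(=O)OC2[P+](c5ccccc5)(c6ccccc6)c7ccccc7.F[B-](F)(F)F
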